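**Retrosynthetic overview**

- The target is reached from its 5-O-triflyl-7,3',4'-tri-O-benzyl flavone by cleaving the sulfonate and then hydrogenolysing the benzyl ethers.
- That flavone is cut at O1–C8a, C4–C4a and O1–C2, giving a ring A aryne and the ring B arylpropiolic acid. Rings A and B are carried intact and ring C is closed last.
- The route rests on one feature of ring A: C4a and C8a are neighbouring carbons bearing the C4 carbonyl and O1, flanked by the C5 oxygen and the C8 methoxy. With the C5 oxygen carried as a triflate and C7–OBn on the mirror line, the aryne precursor is a symmetric 2-silyl-1,3-bis(triflate); one triflate leaves and the other steers the addition.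
- The silyl bis(triflate) comes from syringol by benzylation, dibromination, double hydroxylation, bromination between the hydroxyls, retro-Brook silyl shift and bis-triflation. The acid comes from 5-hydroxyvanillin by benzylation, Corey–Fuchs olefination and carboxylation.

Key step: step 10

Remark: the aryl O–SiMe3 group left after the silyl shift in step 5 is assumed to hydrolyse during the aqueous NH4Cl work-up, as aryl trimethylsilyl ethers generally do, so that both oxygens are free for triflation in step 6.

**Route**

Step 1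
Reactants: 1 2,6-dimethoxyphenol (syringol)
Product: 2 2-(benzyloxy)-1,3-dimethoxybenzene
Conditions: BnBr, K2CO3, DMF, 60 °C
Reagents that add atoms: benzyl bromide, BrCc1ccccc1
Why: Williamson ether synthesis on the phenoxide, which should go cleanly with the reactive benzylic halide despite the two ortho methoxy groups.

Step 2
Reactants: 2 2-(benzyloxy)-1,3-dimethoxybenzene
Product: 3 3-(benzyloxy)-1,5-dibromo-2,4-dimethoxybenzene
Conditions: NBS (2.1 equiv), MeCN, 0 °C to rt, dark
Reagents that add atoms: N-bromosuccinimide, O=C1CCC(=O)N1Br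
Why: Electrophilic aromatic bromination, in which each bromine should enter ortho to one methoxy and para to the other, because the position para to the twisted central benzyloxy group is the least activated.

Step 3
Reactants: 3 3-(benzyloxy)-1,5-dibromo-2,4-dimethoxybenzene
Product: 4 5-(benzyloxy)-4,6-dimethoxybenzene-1,3-diol
Conditions: Pd2(dba)3, tBuXPhos, KOH, 1,4-dioxane/H2O, 100 °C, argon; then aq HCl
Reagents that add atoms: potassium hydroxide, [K+].[OH-]
Why: Palladium-catalysed C–O coupling of aryl bromides with hydroxide (Buchwald-type hydroxylation), where the bulky biaryl phosphine favours the phenol over diaryl ether and both bromides carry only one ortho substituent.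

Step 4
Reactants: 4 5-(benzyloxy)-4,6-dimethoxybenzene-1,3-diol
Product: 5 5-(benzyloxy)-2-bromo-4,6-dimethoxybenzene-1,3-diol
Conditions: NBS (1.0 equiv), CH2Cl2, −78 °C
Reagents that add atoms: N-bromosuccinimide, O=C1CCC(=O)N1Br
Why: Electrophilic aromatic bromination at the single unsubstituted carbon of the resorcinol ring, which is ortho to both hydroxyls and so reacts at low temperature before any oxidation of the ring.

Step 5
Reactants: 5 5-(benzyloxy)-2-bromo-4,6-dimethoxybenzene-1,3-diol
Product: 8 5-(benzyloxy)-4,6-dimethoxy-2-(trimethylsilyl)benzene-1,3-diol, via bis(trimethylsilyl) ether 6 (not isolated), via lithium silylphenoxide 7 (not isolated)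
Conditions: HMDS, THF, 70 °C, then evaporate; n-BuLi, THF, −78 to −20 °C; then aq NH4Cl, rt
Reagents that add atoms: hexamethyldisilazane, C[Si](C)(C)N[Si](C)(C)C
Why: O-silylation followed by bromine–lithium exchange and 1,3 O-to-C silyl migration (retro-Brook rearrangement), driven by exchange of an aryllithium for a phenoxide, with the remaining labile O–SiMe3 group hydrolysed on work-up.

Step 6
Reactants: 8 5-(benzyloxy)-4,6-dimethoxy-2-(trimethylsilyl)benzene-1,3-diol
Product: 9 5-(benzyloxy)-4,6-dimethoxy-2-(trimethylsilyl)-1,3-phenylene bis(trifluoromethanesulfonate)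
Conditions: Tf2O (2.4 equiv), pyridine, CH2Cl2, −78 to 0 °C
Reagents that add atoms: trifluoromethanesulfonic anhydride, O=S(=O)(OS(=O)(=O)C(F)(F)F)C(F)(F)F
Why: O-sulfonylation of both phenols, the standard way to ortho-silylaryl triflates, with a weak amine base and low temperature so that the C–Si bond is kept and no phenoxide-triggered silyl shift sets in at the mono-triflate stage.

Step 7
Reactants: 10 3,4-dihydroxy-5-methoxybenzaldehyde (5-hydroxyvanillin)
Product: 11 3,4-bis(benzyloxy)-5-methoxybenzaldehyde
Conditions: BnBr (2.3 equiv), K2CO3, DMF, 60 °C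
Reagents that add atoms: benzyl bromide, BrCc1ccccc1
Why: Double Williamson ether synthesis on the catechol, to which the aldehyde is inert.

Step 8
Reactants: 11 3,4-bis(benzyloxy)-5-methoxybenzaldehyde
Product: 12 1,2-bis(benzyloxy)-5-(2,2-dibromoethenyl)-3-methoxybenzene
Conditions: CBr4, PPh3, CH2Cl2, 0 °C
Reagents that add atoms: carbon tetrabromide, BrC(Br)(Br)Br
Why: Corey–Fuchs (Ramirez) dibromoolefination of the aromatic aldehyde by the ylide formed from PPh3 and CBr4.

Step 9
Reactants: 12 1,2-bis(benzyloxy)-5-(2,2-dibromoethenyl)-3-methoxybenzene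
Product: 14 3-[3,4-bis(benzyloxy)-5-methoxyphenyl]prop-2-ynoic acid, via lithium acetylide 13 (not isolated)
Conditions: n-BuLi (2.2 equiv), THF, −78 to 0 °C; CO2, −78 °C to rt; aq HCl
Reagents that add atoms: carbon dioxide, O=C=O
Why: Second stage of the Corey–Fuchs sequence (bromine–lithium exchange, rearrangement to the alkyne and deprotonation) with the lithium acetylide trapped by carboxylation, conditions under which benzyl ethers are stable at low temperature.

Step 10
Reactants: 9 5-(benzyloxy)-4,6-dimethoxy-2-(trimethylsilyl)-1,3-phenylene bis(trifluoromethanesulfonate); 14 3-[3,4-bis(benzyloxy)-5-methoxyphenyl]prop-2-ynoic acid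
Product: 17 7-(benzyloxy)-2-[3,4-bis(benzyloxy)-5-methoxyphenyl]-6,8-dimethoxy-4-oxo-4H-chromen-5-yl trifluoromethanesulfonate, via triflyloxy aryne 15 (not isolated), via caesium 2-acylphenoxide 16 (not isolated)
Conditions: CsF (4 equiv), THF, sealed tube, 100 °C
Reagents that add atoms: none
Why: Fluoride removes the silyl group of 9 and one of the two equivalent triflates leaves, so a single aryne 15 across C4a–C8a forms; the caesium carboxylate of 14 adds at C8a, the C4a anion attacks the ester carbonyl through a four-membered intermediate that opens to the 2-acylphenoxide 16 (net insertion into the C–O bond, forming O1–C8a and C4–C4a), and the phenoxide then closes ring C by 6-endo-dig conjugate addition to the ynone (O1–C2). The closest known reaction type is the fluoride-mediated C–O insertion of arynes into carboxylic acids, which with arylpropiolic acids gives flavones directly, combined with the known directing effect of a triflyloxy group in 3-(triflyloxy)arynes. No stereocentre is formed. The step needs the carboxylate to add at C8a and not at C4a: the C5 triflyloxy group is a much stronger σ-acceptor and a larger group than the C8 methoxy, so the aryne should be distorted and shielded in favour of attack at the carbon remote from the triflate, which also places the developing negative charge next to the better acceptor. It also needs acyl transfer to outrun loss of triflate from the ortho anion, which is expected because the anion sits next to a highly electrophilic aryl ynoate carbonyl, a situation in which ortho-metallated aryl esters rearrange faster than they can be intercepted. The 6-endo over 5-exo closure follows the polarity of the ynone, whose β-carbon is the electrophilic site.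

Step 11
Reactants: 17 7-(benzyloxy)-2-[3,4-bis(benzyloxy)-5-methoxyphenyl]-6,8-dimethoxy-4-oxo-4H-chromen-5-yl trifluoromethanesulfonate
Product: 18 7-(benzyloxy)-2-[3,4-bis(benzyloxy)-5-methoxyphenyl]-5-hydroxy-6,8-dimethoxy-4H-chromen-4-one
Conditions: Et4NOH (aq, 2 equiv), 1,4-dioxane, rt; then aq NH4Cl
Reagents that add atoms: none
Why: Cleavage of an aryl triflate by hydroxide attack at sulfur (S–O cleavage), eased because the C5 phenoxide peri to the C4 carbonyl is a good leaving group, under conditions mild enough to leave the chromone and the benzyl ethers intact.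

Step 12
Reactants: 18 7-(benzyloxy)-2-[3,4-bis(benzyloxy)-5-methoxyphenyl]-5-hydroxy-6,8-dimethoxy-4H-chromen-4-one
Product: 19 2-(3,4-dihydroxy-5-methoxyphenyl)-5,7-dihydroxy-6,8-dimethoxy-4H-chromen-4-one (5,7,3',4'-tetrahydroxy-6,8,5'-trimethoxyflavone)
Conditions: H2 (1 atm), 10% Pd/C, EtOAc/MeOH, rt
Reagents that add atoms: none
Why: Catalytic hydrogenolysis of the three benzyl ethers, which at ambient pressure and temperature should not reduce the C2–C3 bond of the chromone or touch the methyl ethers.

**Compound list**

1 | 2,6-dimethoxyphenol (syringol) | COc1cccc(OC)c1O | starting material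
2 | 2-(benzyloxy)-1,3-dimethoxybenzene | COc1cccc(OC)c1OCc1ccccc1 | intermediate
3 | 3-(benzyloxy)-1,5-dibromo-2,4-dimethoxybenzene | COc1c(Br)cc(Br)c(OC)c1OCc1ccccc1 | intermediate
4 | 5-(benzyloxy)-4,6-dimethoxybenzene-1,3-diol | COc1c(O)cc(O)c(OC)c1OCc1ccccc1 | intermediate
5 | 5-(benzyloxy)-2-bromo-4,6-dimethoxybenzene-1,3-diol | COc1c(O)c(Br)c(O)c(OC)c1OCc1ccccc1 | intermediate
6 | {[5-(benzyloxy)-2-bromo-4,6-dimethoxy-1,3-phenylene]bis(oxy)}bis(trimethylsilane) | COc1c(O[Si](C)(C)C)c(Br)c(O[Si](C)(C)C)c(OC)c1OCc1ccccc1 | intermediate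
7 | lithium 5-(benzyloxy)-4,6-dimethoxy-2-(trimethylsilyl)-3-[(trimethylsilyl)oxy]phenolate | COc1c([O-])c([Si](C)(C)C)c(O[Si](C)(C)C)c(OC)c1OCc1ccccc1.[Li+] | intermediate
8 | 5-(benzyloxy)-4,6-dimethoxy-2-(trimethylsilyl)benzene-1,3-diol | COc1c(O)c([Si](C)(C)C)c(O)c(OC)c1OCc1ccccc1 | intermediate
9 | 5-(benzyloxy)-4,6-dimethoxy-2-(trimethylsilyl)-1,3-phenylene bis(trifluoromethanesulfonate) | C[Si](C)(C)c1c(OS(=O)(=O)C(F)(F)F)c(OC)c(OCc2ccccc2)c(OC)c1OS(=O)(=O)C(F)(F)F | intermediate
10 | 3,4-dihydroxy-5-methoxybenzaldehyde (5-hydroxyvanillin) | COc1cc(C=O)cc(O)c1O | starting material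
11 | 3,4-bis(benzyloxy)-5-methoxybenzaldehyde | COc1cc(C=O)cc(OCc2ccccc2)c1OCc1ccccc1 | intermediate
12 | 1,2-bis(benzyloxy)-5-(2,2-dibromoethenyl)-3-methoxybenzene | COc1cc(C=C(Br)Br)cc(OCc2ccccc2)c1OCc1ccccc1 | intermediate
13 | lithium [3,4-bis(benzyloxy)-5-methoxyphenyl]acetylide | [Li]C#Cc1cc(OC)c(OCc2ccccc2)c(OCc2ccccc2)c1 | intermediate
14 | 3-[3,4-bis(benzyloxy)-5-methoxyphenyl]prop-2-ynoic acid | OC(=O)C#Cc1cc(OC)c(OCc2ccccc2)c(OCc2ccccc2)c1 | intermediate
15 | 3-(benzyloxy)-2,4-dimethoxy-5,6-didehydrophenyl trifluoromethanesulfonate (aryne) | COC1=C(OCc2ccccc2)C(OC)=C(OS(=O)(=O)C(F)(F)F)C#C1 | intermediate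
16 | caesium 3-(benzyloxy)-6-{3-[3,4-bis(benzyloxy)-5-methoxyphenyl]prop-2-ynoyl}-2,4-dimethoxy-5-[(trifluoromethanesulfonyl)oxy]phenolate | COc1cc(C#CC(=O)c2c([O-])c(OC)c(OCc3ccccc3)c(OC)c2OS(=O)(=O)C(F)(F)F)cc(OCc2ccccc2)c1OCc1ccccc1.[Cs+] | intermediate
17 | 7-(benzyloxy)-2-[3,4-bis(benzyloxy)-5-methoxyphenyl]-6,8-dimethoxy-4-oxo-4H-chromen-5-yl trifluoromethanesulfonate | COc1cc(-c2cc(=O)c3c(OS(=O)(=O)C(F)(F)F)c(OC)c(OCc4ccccc4)c(OC)c3o2)cc(OCc2ccccc2)c1OCc1ccccc1 | intermediate
18 | 7-(benzyloxy)-2-[3,4-bis(benzyloxy)-5-methoxyphenyl]-5-hydroxy-6,8-dimethoxy-4H-chromen-4-one | COc1cc(-c2cc(=O)c3c(O)c(OC)c(OCc4ccccc4)c(OC)c3o2)cc(OCc2ccccc2)c1OCc1ccccc1 | intermediate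
19 | 2-(3,4-dihydroxy-5-methoxyphenyl)-5,7-dihydroxy-6,8-dimethoxy-4H-chromen-4-one | COc1cc(-c2cc(=O)c3c(O)c(OC)c(O)c(OC)c3o2)cc(O)c1O | target

**Step count**

Total steps: 12. Longest linear sequence: 9 steps (steps 1 to 6, then 10 to 12, from syringol). The ring B branch (steps 7 to 9) joins at step 10.

**Steps most likely to fail**

1. Step 10. Four processes could spoil it:
   - the carboxylate may add at the aryne carbon next to the triflate if the pull of the C8 methoxy competes, which would give the regioisomeric flavone;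
   - the ortho anion may lose triflate before acyl transfer, which generates a second aryne and oligomers;
   - the anion may be protonated, which stops at the O-aryl ester;
   - the propiolate may decarboxylate on heating.

   Partial cleavage of the C5 triflate by hot CsF would be harmless, since it leads to 18. The fallback sets out from 4 and 11 and comes back at 18. It uses the classical chalcone route, which needs no regiochemical decision because 4 is symmetric. Friedel–Crafts C-acetylation of 4 at its only free ring carbon (Ac2O, BF3·OEt2, CH2Cl2, 0 °C to rt) should give 1-[4-(benzyloxy)-2,6-dihydroxy-3,5-dimethoxyphenyl]ethan-1-one F1. Claisen–Schmidt condensation of this ketone with aldehyde 11 (KOH, EtOH/H2O, rt) should give (E)-1-[4-(benzyloxy)-2,6-dihydroxy-3,5-dimethoxyphenyl]-3-[3,4-bis(benzyloxy)-5-methoxyphenyl]prop-2-en-1-one F2. Oxidative cyclisation of the 2'-hydroxychalcone (catalytic I2, DMSO, 120 °C) then closes ring C and gives 18, which goes on through step 12.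

2. Step 5. The hindered aryllithium may be protonated before the silyl group migrates, the migration may stay incomplete, and the electron-rich arylsilane may lose silicon by protodesilylation on work-up. The fallback sets out from 5 and comes back at 8, with silicon brought in from outside instead of by migration. Bis-O-allylation (allyl bromide, K2CO3, DMF) should give 1,3-bis(allyloxy)-5-(benzyloxy)-2-bromo-4,6-dimethoxybenzene F3. Bromine–lithium exchange and prompt silylation (n-BuLi, THF, −78 °C, then TMSCl) should give [2,6-bis(allyloxy)-4-(benzyloxy)-3,5-dimethoxyphenyl]trimethylsilane F4. Neutral deallylation (Pd(PPh3)4, morpholine, THF, rt) should then give 8 without exposure to acid.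

3. Step 3. The second C–O coupling may stall at the bromophenol, hydrodebromination and diaryl ether formation may compete, and the electron-rich resorcinol may be oxidised by air in hot alkali. The fallback sets out from 3 and comes back at 4, replacing direct hydroxylation by borylation and oxidation. Double Miyaura borylation (B2pin2, Pd(dppf)Cl2, KOAc, 1,4-dioxane, 90 °C) should give 2,2'-[5-(benzyloxy)-4,6-dimethoxy-1,3-phenylene]bis(4,4,5,5-tetramethyl-1,3,2-dioxaborolane) F5. Oxidation of both C–B bonds (H2O2, NaOH, THF/H2O, 0 °C) should give 4.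

**Further compounds**

F1 | step 10 | 1-[4-(benzyloxy)-2,6-dihydroxy-3,5-dimethoxyphenyl]ethan-1-one | CC(=O)c1c(O)c(OC)c(OCc2ccccc2)c(OC)c1O
F2 | step 10 | (E)-1-[4-(benzyloxy)-2,6-dihydroxy-3,5-dimethoxyphenyl]-3-[3,4-bis(benzyloxy)-5-methoxyphenyl]prop-2-en-1-one | COc1cc(/C=C/C(=O)c2c(O)c(OC)c(OCc3ccccc3)c(OC)c2O)cc(OCc2ccccc2)c1OCc1ccccc1
F3 | step 5 | 1,3-bis(allyloxy)-5-(benzyloxy)-2-bromo-4,6-dimethoxybenzene | C=CCOc1c(Br)c(OCC=C)c(OC)c(OCc2ccccc2)c1OC
F4 | step 5 | [2,6-bis(allyloxy)-4-(benzyloxy)-3,5-dimethoxyphenyl]trimethylsilane | C=CCOc1c([Si](C)(C)C)c(OCC=C)c(OC)c(OCc2ccccc2)c1OC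
F5 | step 3 | 2,2'-[5-(benzyloxy)-4,6-dimethoxy-1,3-phenylene]bis(4,4,5,5-tetramethyl-1,3,2-dioxaborolane) | COc1c(B2OC(C)(C)C(C)(C)O2)cc(B2OC(C)(C)C(C)(C)O2)c(OC)c1OCc1ccccc1
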